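**Plan**
Retrosynthetic cuts, in order: the C5–propenyl bond (Suzuki–Miyaura coupling of an aryl bromide); the C3 methyl, read as a reduced CO2Me; the C3–C3a bond, cut by reversing a 1,2-shift of the ring A carbon, which re-expands the dihydrofuran to the pyranone ring of a flavanone; and the C2–aryl bond of that flavanone (conjugate addition to a chromone).
Enabling feature: C3 of the dihydrofuran ring carries exactly one exocyclic carbon and is bonded to C3a, which lies para to the C6 methoxy group and ortho to O1 of ring A. The target is therefore a ring-contracted 7-methoxyflavanone whose old C4 has left the ring, and this electron-rich ring A carbon is an excellent migrating group.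
Forward order: ring A is bought (paeonol) and brominated, the pyranone ring is built (chromone), the trimethoxyphenyl ring B is attached at C2, the six-membered ring is contracted to the dihydrofuran, the ester is reduced to methyl, and the propenyl chain is joined last.
Stereochemistry: C2 (R) comes from the ligand-controlled enantioselective conjugate addition. C3 (R) is relayed from C2 in the ring contraction (iodine enters anti to the C2 aryl, the shift inverts C3, giving the trans ester, which is also the more stable epimer). The (E)-alkene is carried in with the boronate.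

Key step: step 4

Assumption: the (S)-configured pyridine–oxazoline ligand is taken to deliver the aryl group to the chromone face that gives the (2R)-flavanone, by analogy with its behaviour on cyclic enones; if the opposite sense were found, the (R)-ligand would be used.

Step 1
Reactants: 1 paeonol [1-(2-hydroxy-4-methoxyphenyl)ethanone]
Product: 2 1-(5-bromo-2-hydroxy-4-methoxyphenyl)ethanone
Conditions: NBS (1.05 equiv), MeCN, 0 °C → rt
Reagents that add atoms: N-bromosuccinimide, O=C1CCC(=O)N1Br
Why: Electrophilic aromatic bromination should occur at C5 of the acetophenone, the position para to the hydroxyl and ortho to the methoxy group, because the alternative C3 is flanked by both oxygens.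

Step 2
Reactants: 2 1-(5-bromo-2-hydroxy-4-methoxyphenyl)ethanone
Product: 4 6-bromo-7-methoxy-4H-chromen-4-one, via enaminone 3 (not isolated)
Conditions: Me2NCH(OMe)2 (2 equiv), toluene, 100 °C; evaporate; then conc. HCl, CH2Cl2, 40 °C
Reagents that add atoms: N,N-dimethylformamide dimethyl acetal, COC(OC)N(C)C
Why: Condensation of the acetyl methyl with the amide acetal gives the enaminone, and acid then drives conjugate addition of the phenol oxygen and loss of dimethylamine to close the 4-pyranone ring, the standard chromone synthesis.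

Step 3
Reactants: 4 6-bromo-7-methoxy-4H-chromen-4-one; 5 3,4,5-trimethoxyphenylboronic acid
Product: 6 (2R)-6-bromo-7-methoxy-2-(3,4,5-trimethoxyphenyl)chroman-4-one
Conditions: Pd(OCOCF3)2 (5 mol %), (S)-4-tert-butyl-2-(pyridin-2-yl)-4,5-dihydrooxazole (6 mol %), NH4PF6 (30 mol %), H2O (5 equiv), ClCH2CH2Cl, 60 °C, air
Reagents that add atoms: none
Why: Asymmetric conjugate addition of an arylboronic acid to a chromone under divalent palladium catalysis (transmetallation, enantiodetermining insertion of C2=C3 into the aryl–palladium bond, protonolysis of the palladium enolate by water), in which the tert-butyl group of the ligand shields one face and sets C2 as R; palladium stays divalent, so the aryl C–Br bond should not be engaged.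

Step 4
Reactants: 6 (2R)-6-bromo-7-methoxy-2-(3,4,5-trimethoxyphenyl)chroman-4-one
Product: 9 methyl (2R,3R)-5-bromo-6-methoxy-2-(3,4,5-trimethoxyphenyl)-2,3-dihydro-1-benzofuran-3-carboxylate, via enol ether 7 (not isolated), via iodane ketal 8 (not isolated)
Conditions: PhI(OAc)2 (1.2 equiv), H2SO4 (cat.), HC(OMe)3 (solvent), 0 °C → rt
Reagents that add atoms: trimethyl orthoformate, COC(OC)OC
Why: Acid and HC(OMe)3 convert ketone 6 into enol ether 7, which the electrophilic trivalent iodine reagent attacks at C3 anti to the C2 aryl group while methanol adds at C4 to give the α-iodanyl ketal 8; the C4–C4a bond, antiperiplanar to the equatorial C3–I bond, then shifts to C3 with loss of PhI, and the resulting dimethoxycarbenium ion is demethylated by acetate to the methyl ester. The closest known reaction type is the hypervalent-iodine oxidative 1,2-aryl shift of aryl ketones to arylacetic esters, in its ring-contracting form on flavanones. The dihydrofuran ring is closed by 3-exo-tet attack of the ipso carbon C4a on C3 (phenonium-type spirocyclopropane) followed by cleavage of the old C4–C4a bond, that is, a suprafacial 1,2-shift that contracts the six-membered pyranone to the five-membered ring and leaves old C4 as the exocyclic ester carbon. The new stereocentre C3 is controlled by C2: iodine enters trans to the C2 aryl, the shift inverts C3, and the ester ends trans to the aryl, which is also the thermodynamically preferred arrangement at this epimerisable centre. The step needs migration of ring A (C4a) in preference to migration of the C2 aryl (isoflavone) or loss of H3 (flavone); this is secured by the C7 methoxy group para and O1 ortho to C4a, which stabilise the bridged cation, whereas the 3,4,5-trimethoxyphenyl ring, with its para methoxy twisted out of conjugation and no antiperiplanar alignment to the equatorial C3–I bond, should migrate poorly.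

Step 5
Reactants: 9 methyl (2R,3R)-5-bromo-6-methoxy-2-(3,4,5-trimethoxyphenyl)-2,3-dihydro-1-benzofuran-3-carboxylate
Product: 10 [(2R,3S)-5-bromo-6-methoxy-2-(3,4,5-trimethoxyphenyl)-2,3-dihydro-1-benzofuran-3-yl]methanol
Conditions: i-Bu2AlH (2.5 equiv), CH2Cl2, −78 → 0 °C; aq. KNaC4H4O6 work-up
Reagents that add atoms: none
Why: Hydride reduction of the ester to the primary alcohol with a Lewis-acidic, non-basic aluminium hydride at low temperature should leave the epimerisable C3, the benzylic ether C2 and the aryl bromide untouched (the C3 descriptor changes only through substituent priority).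

Step 6
Reactants: 10 [(2R,3S)-5-bromo-6-methoxy-2-(3,4,5-trimethoxyphenyl)-2,3-dihydro-1-benzofuran-3-yl]methanol
Product: 11 [(2R,3S)-5-bromo-6-methoxy-2-(3,4,5-trimethoxyphenyl)-2,3-dihydro-1-benzofuran-3-yl]methyl 4-methylbenzenesulfonate
Conditions: TsCl (1.5 equiv), Et3N (2 equiv), DMAP (cat.), CH2Cl2, 0 °C → rt
Reagents that add atoms: p-toluenesulfonyl chloride, Cc1ccc(cc1)S(Cl)(=O)=O
Why: Sulfonylation of the primary alcohol under nucleophilic catalysis turns the hydroxyl into a leaving group without touching either stereocentre.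

Step 7
Reactants: 11 [(2R,3S)-5-bromo-6-methoxy-2-(3,4,5-trimethoxyphenyl)-2,3-dihydro-1-benzofuran-3-yl]methyl 4-methylbenzenesulfonate
Product: 12 (2R,3R)-5-bromo-6-methoxy-3-methyl-2-(3,4,5-trimethoxyphenyl)-2,3-dihydro-1-benzofuran
Conditions: LiEt3BH (3 equiv), THF, 0 °C → rt
Reagents that add atoms: none
Why: SN2 displacement of the primary tosylate by the strongly nucleophilic hydride donor should give the methyl group; C3 is not the reacting centre and keeps its configuration, and the aryl bromide is expected to be inert to this reagent at or below room temperature.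

Step 8
Reactants: 12 (2R,3R)-5-bromo-6-methoxy-3-methyl-2-(3,4,5-trimethoxyphenyl)-2,3-dihydro-1-benzofuran; 13 (E)-prop-1-enylboronic acid pinacol ester
Product: 14 (2R,3R)-6-methoxy-3-methyl-5-[(E)-prop-1-enyl]-2-(3,4,5-trimethoxyphenyl)-2,3-dihydro-1-benzofuran (target)
Conditions: Pd(OAc)2 (3 mol %), 2-dicyclohexylphosphino-2',6'-dimethoxybiphenyl (6 mol %), K3PO4 (3 equiv), toluene/H2O (10:1), 80 °C
Reagents that add atoms: none
Why: Suzuki–Miyaura coupling (oxidative addition of the aryl bromide to zerovalent palladium formed in situ, transmetallation, reductive elimination) should join the propenyl group with retention of the E geometry of the boronate, the bulky biarylphosphine serving the electron-rich ortho-substituted bromide, and neither stereocentre is involved.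

**Compound list**
1 | paeonol, 1-(2-hydroxy-4-methoxyphenyl)ethanone | CC(=O)c1ccc(OC)cc1O | starting material
2 | 1-(5-bromo-2-hydroxy-4-methoxyphenyl)ethanone | CC(=O)c1cc(Br)c(OC)cc1O | intermediate
3 | (E)-1-(5-bromo-2-hydroxy-4-methoxyphenyl)-3-(dimethylamino)prop-2-en-1-one (enaminone) | CN(C)/C=C/C(=O)c1cc(Br)c(OC)cc1O | intermediate (not isolated)
4 | 6-bromo-7-methoxy-4H-chromen-4-one | COc1cc2occc(=O)c2cc1Br | intermediate
5 | 3,4,5-trimethoxyphenylboronic acid | COc1cc(B(O)O)cc(OC)c1OC | starting material
6 | (2R)-6-bromo-7-methoxy-2-(3,4,5-trimethoxyphenyl)chroman-4-one | COc1cc2O[C@@H](c3cc(OC)c(OC)c(OC)c3)CC(=O)c2cc1Br | intermediate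
7 | (2R)-6-bromo-4,7-dimethoxy-2-(3,4,5-trimethoxyphenyl)-2H-chromene (enol ether) | COC1=C[C@H](c2cc(OC)c(OC)c(OC)c2)Oc2cc(OC)c(Br)cc12 | intermediate (not isolated)
8 | (2S,3S)-3-[acetoxy(phenyl)-λ3-iodanyl]-6-bromo-4,4,7-trimethoxy-2-(3,4,5-trimethoxyphenyl)chromane (iodine trans to the C2 aryl; C2 spatially as in 6) | COc1cc2O[C@@H](c3cc(OC)c(OC)c(OC)c3)[C@H](I(OC(C)=O)c3ccccc3)C(OC)(OC)c2cc1Br | intermediate (not isolated)
9 | methyl (2R,3R)-5-bromo-6-methoxy-2-(3,4,5-trimethoxyphenyl)-2,3-dihydro-1-benzofuran-3-carboxylate (trans) | Brc1cc2c(cc1OC)O[C@@H](c1cc(OC)c(OC)c(OC)c1)[C@@H]2C(=O)OC | intermediate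
10 | [(2R,3S)-5-bromo-6-methoxy-2-(3,4,5-trimethoxyphenyl)-2,3-dihydro-1-benzofuran-3-yl]methanol (trans) | Brc1cc2c(cc1OC)O[C@@H](c1cc(OC)c(OC)c(OC)c1)[C@@H]2CO | intermediate
11 | [(2R,3S)-5-bromo-6-methoxy-2-(3,4,5-trimethoxyphenyl)-2,3-dihydro-1-benzofuran-3-yl]methyl 4-methylbenzenesulfonate (trans) | Brc1cc2c(cc1OC)O[C@@H](c1cc(OC)c(OC)c(OC)c1)[C@@H]2COS(=O)(=O)c1ccc(C)cc1 | intermediate
12 | (2R,3R)-5-bromo-6-methoxy-3-methyl-2-(3,4,5-trimethoxyphenyl)-2,3-dihydro-1-benzofuran (trans) | Brc1cc2c(cc1OC)O[C@@H](c1cc(OC)c(OC)c(OC)c1)[C@@H]2C | intermediate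
13 | (E)-prop-1-enylboronic acid pinacol ester | C/C=C/B1OC(C)(C)C(C)(C)O1 | starting material
14 | (2R,3R)-6-methoxy-3-methyl-5-[(E)-prop-1-enyl]-2-(3,4,5-trimethoxyphenyl)-2,3-dihydro-1-benzofuran (trans) | C/C=C/c1cc2c(cc1OC)O[C@@H](c1cc(OC)c(OC)c(OC)c1)[C@@H]2C | target

Total step count: 8
Longest linear sequence: 8 steps (1 → 14)

**Steps most likely to fail**

1. Step 4 (oxidative ring contraction). What may go wrong: migration of the C2 aryl group instead of ring A, loss of H3 from the iodane (dehydrogenation of the pyranone ring), attack of the electrophilic iodine reagent on the trimethoxyphenyl ring, or acid-induced opening of the pyranone ring with erosion of optical purity. Fallback, from 6 back to 9: a Wolff ring contraction, which forms the same bond through a carbene and avoids the oxidant. Ketone 6 would be acylated at C3 (LiN(SiMe3)2, THF, −78 °C; CF3CO2CH2CF3) to give (2R)-6-bromo-7-methoxy-3-(trifluoroacetyl)-2-(3,4,5-trimethoxyphenyl)chroman-4-one F1, used crude. Deacylative diazo transfer (MsN3, Et3N, MeCN, rt) would give (2S)-6-bromo-3-diazo-7-methoxy-2-(3,4,5-trimethoxyphenyl)chroman-4-one F2 (C2 spatially unchanged; the descriptor changes only through priority). Irradiation (365 nm, MeOH, rt) should expel nitrogen with migration of the ring A carbon from C4 to C3 to give the ketene 5-bromo-6-methoxy-3-(oxomethylidene)-2-(3,4,5-trimethoxyphenyl)-2,3-dihydro-1-benzofuran F3. Methanol traps it as a mixture of 9 and its cis epimer methyl (2R,3S)-5-bromo-6-methoxy-2-(3,4,5-trimethoxyphenyl)-2,3-dihydro-1-benzofuran-3-carboxylate F4, and NaOMe (cat.), MeOH, 0 °C should equilibrate F4 to the trans ester 9. The low temperature of the enolate step is chosen to suppress base-induced opening of the pyranone ring.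

2. Step 3 (asymmetric conjugate addition). What may go wrong: sluggish insertion into the electron-rich 7-methoxychromone, protodeboronation of the electron-rich boronic acid, or insufficient facial selectivity. Fallback, from 2 back to 6: Claisen–Schmidt condensation of 2 with 3,4,5-trimethoxybenzaldehyde (KOH, EtOH, rt) would give (E)-1-(5-bromo-2-hydroxy-4-methoxyphenyl)-3-(3,4,5-trimethoxyphenyl)prop-2-en-1-one F5. Oxa-Michael ring closure (NaOAc, EtOH, reflux) would give racemic 6-bromo-7-methoxy-2-(3,4,5-trimethoxyphenyl)chroman-4-one F6. Preparative chromatography on a chiral stationary phase (amylose tris(3,5-dimethylphenylcarbamate), supercritical CO2/MeOH) would deliver 6. The unwanted (2S)-6-bromo-7-methoxy-2-(3,4,5-trimethoxyphenyl)chroman-4-one F7 is returned to the F5/F6 equilibrium with base and resolved again.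

3. Step 7 (hydride displacement of the tosylate). What may go wrong: attack of hydride at sulfur with return to the alcohol, elimination towards the exocyclic alkene and on to the aromatic benzofuran, or slow hydrodebromination of ring A. Fallback, from 10 back to 12 (bypasses steps 6 and 7): iodination of 10 (I2, PPh3, imidazole, CH2Cl2, 0 °C → rt) would give (2R,3R)-5-bromo-3-(iodomethyl)-6-methoxy-2-(3,4,5-trimethoxyphenyl)-2,3-dihydro-1-benzofuran F8. Reduction with Zn dust in AcOH at rt (zinc insertion into the C–I bond and protonolysis) should then give 12 without touching the aryl bromide.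

**Further compounds**
F1 | step 4 | (2R)-6-bromo-7-methoxy-3-(trifluoroacetyl)-2-(3,4,5-trimethoxyphenyl)chroman-4-one (C3 epimers and enol form) | COc1cc2O[C@@H](c3cc(OC)c(OC)c(OC)c3)C(C(=O)C(F)(F)F)C(=O)c2cc1Br
F2 | step 4 | (2S)-6-bromo-3-diazo-7-methoxy-2-(3,4,5-trimethoxyphenyl)chroman-4-one | COc1cc2O[C@@H](c3cc(OC)c(OC)c(OC)c3)C(=[N+]=[N-])C(=O)c2cc1Br
F3 | step 4 | 5-bromo-6-methoxy-3-(oxomethylidene)-2-(3,4,5-trimethoxyphenyl)-2,3-dihydro-1-benzofuran (ketene; C2 spatially as in 6) | COc1cc2O[C@@H](c3cc(OC)c(OC)c(OC)c3)C(=C=O)c2cc1Br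
F4 | step 4 | methyl (2R,3S)-5-bromo-6-methoxy-2-(3,4,5-trimethoxyphenyl)-2,3-dihydro-1-benzofuran-3-carboxylate (cis) | Brc1cc2c(cc1OC)O[C@@H](c1cc(OC)c(OC)c(OC)c1)[C@H]2C(=O)OC
F5 | step 3 | (E)-1-(5-bromo-2-hydroxy-4-methoxyphenyl)-3-(3,4,5-trimethoxyphenyl)prop-2-en-1-one | COc1cc(O)c(cc1Br)C(=O)/C=C/c1cc(OC)c(OC)c(OC)c1
F6 | step 3 | racemic 6-bromo-7-methoxy-2-(3,4,5-trimethoxyphenyl)chroman-4-one | COc1cc2OC(c3cc(OC)c(OC)c(OC)c3)CC(=O)c2cc1Br
F7 | step 3 | (2S)-6-bromo-7-methoxy-2-(3,4,5-trimethoxyphenyl)chroman-4-one | COc1cc2O[C@H](c3cc(OC)c(OC)c(OC)c3)CC(=O)c2cc1Br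
F8 | step 7 | (2R,3R)-5-bromo-3-(iodomethyl)-6-methoxy-2-(3,4,5-trimethoxyphenyl)-2,3-dihydro-1-benzofuran (trans) | Brc1cc2c(cc1OC)O[C@@H](c1cc(OC)c(OC)c(OC)c1)[C@@H]2CI
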